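**Strategy.** The target is cut at the C6–C5' biaryl bond. In ring A the 7-OH sits ortho to that bond, and in unit B the carbonyl carbon C4' hangs from C4a', the ortho neighbour of C5', so an O7–C4' ester ties the two arenes into a six-membered lactone. A palladium-catalysed intramolecular C–H arylation of a 6-bromochromon-7-yl 2,3-dimethoxybenzoate forges C6–C5' and the lactone ring in one operation, and the bridge carbonyl is kept as C4' of the second pyranone. The precursor is the 7-O-(2,3-dimethoxybenzoyl) ester of 6-bromo-7-hydroxy-2-(2-phenylethyl)chromone, whose benzoate has a single free ortho C–H.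

Key step: step 3

Assumption: the target carries no stereodescriptor; the C6–C5' axis has only O7 and C4a' as non-hydrogen ortho groups and is treated as freely rotating, so no axial control is planned.

Step 1
Reactants: 1 1-(5-bromo-2,4-dihydroxyphenyl)ethanone; 2 ethyl 3-phenylpropanoate
Product: 4 6-bromo-7-hydroxy-2-(2-phenylethyl)-4H-chromen-4-one, via open-chain diketone 3 (not isolated)
Conditions: NaH (6 equiv), 2 (3 equiv), THF, 0 °C → reflux; then conc. HCl, MeOH, reflux, same flask
Reagents that add atoms: none
Why: Crossed Claisen condensation of the sodium polyanion of 1 with ester 2 should give diketonate 3 (aryl bromide and phenoxides are inert to NaH), and acid then drives cyclodehydration in which the 2-OH, the only hydroxyl ortho to the acyl group, adds to the distal carbonyl to close the 4-pyranone, as in the classical conversion of resacetophenone into 7-hydroxychromones.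

Step 2
Reactants: 4 6-bromo-7-hydroxy-2-(2-phenylethyl)-4H-chromen-4-one; 5 2,3-dimethoxybenzoic acid
Product: 6 6-bromo-4-oxo-2-(2-phenylethyl)-4H-chromen-7-yl 2,3-dimethoxybenzoate
Conditions: DCC (1.2 equiv), DMAP (0.1 equiv), CH2Cl2, 0 °C → rt
Reagents that add atoms: none
Why: Steglich esterification, in which DMAP relays the O-acylisourea of 5 as an N-acylpyridinium to the single, acidic 7-OH of 4, while the chromone and the aryl bromide are untouched.

Step 3
Reactants: 6 6-bromo-4-oxo-2-(2-phenylethyl)-4H-chromen-7-yl 2,3-dimethoxybenzoate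
Product: 7 lactone-bridged biaryl, the O7→carboxyl lactone of 6-(2-carboxy-3,4-dimethoxyphenyl)-7-hydroxy-2-(2-phenylethyl)-4H-chromen-4-one (a 7,8-dimethoxy-6H-benzo[c]chromen-6-one with the pyranone of ring A fused at its 2,3-bond)
Conditions: Pd(OAc)2 (5 mol %), PCy3·HBF4 (10 mol %), K2CO3 (2 equiv), PivOH (30 mol %), dry DMA, 110 °C, argon
Reagents that add atoms: none
Why: Zerovalent palladium formed from Pd(OAc)2 and PCy3 should add oxidatively to the C6–Br bond of ring A; palladium-bound pivalate then removes the lone ortho hydrogen of the benzoate by concerted metalation–deprotonation, giving a diaryl palladacycle of seven ring atoms, and reductive elimination forms C6–C5'. The closest known reaction type is the palladium-catalysed intramolecular direct arylation of ester- and amide-tethered haloarenes to benzo[c]chromen-6-ones and phenanthridinones. The one new ring is the six-membered lactone (C6, C7, O7, ester carbon, benzoate C1, benzoate C6), closed by the C–C reductive elimination itself. No stereocentre is created. Site selectivity on ring A is fixed by the bromine carried at C6 from compound 1, and on the benzoate by the methoxy group at C2, which leaves C6–H as the only ortho position the tether can deliver to palladium. The electron-poor C–H next to the ester suits carboxylate-assisted palladation, and anhydrous carbonate should keep the aryl ester intact.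

Step 4
Reactants: 7 lactone-bridged biaryl; 8 4-phenylbutan-2-one
Product: 10 1-{6-[7-hydroxy-4-oxo-2-(2-phenylethyl)-4H-chromen-6-yl]-2,3-dimethoxyphenyl}-5-phenylpentane-1,3-dione, via lithium enolate 9 (not isolated)
Conditions: LiN(iPr)2 (3.1 equiv), 8 (3.0 equiv), THF, −78 °C, 30 min; then 7 in THF, −78 → −20 °C; 1 M HCl quench
Reagents that add atoms: none
Why: Claisen-type C-acylation of the kinetic methyl-side lithium enolate by the lactone, an activated aryl ester whose chromon-7-olate leaves readily; a second equivalent of enolate turns the product into its diketonate, which should block over-addition and relactonisation, while the vinylogous-ester carbonyl and fully substituted C2 of ring A are far less electrophilic.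

Step 5
Reactants: 10 1-{6-[7-hydroxy-4-oxo-2-(2-phenylethyl)-4H-chromen-6-yl]-2,3-dimethoxyphenyl}-5-phenylpentane-1,3-dione
Product: 12 8-hydroxy-5-[7-hydroxy-4-oxo-2-(2-phenylethyl)-4H-chromen-6-yl]-2-(2-phenylethyl)-4H-chromen-4-one, via catechol diketone 11 (not isolated)
Conditions: BBr3 (8 equiv), CH2Cl2, −78 °C → rt; then MeOH, 60 °C; aqueous work-up
Reagents that add atoms: none
Why: BBr3 ether cleavage, fastest at the methoxy group chelated to the aryl ketone, frees both phenols of ring B, and the HBr released on methanolysis should catalyse cyclodehydration of the o-hydroxyaryl 1,3-diketone by attack of the ortho OH on the distal carbonyl to give the aromatic pyranone; any reversible O7–C4' hemiketal reopens and drains to the chromone.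

**Compound list**

1 | 1-(5-bromo-2,4-dihydroxyphenyl)ethanone | CC(=O)c1cc(Br)c(O)cc1O | starting material
2 | ethyl 3-phenylpropanoate | CCOC(=O)CCc1ccccc1 | starting material
3 | 1-(5-bromo-2,4-dihydroxyphenyl)-5-phenylpentane-1,3-dione (open-chain diketone, formed in the flask) | O=C(CC(=O)CCc1ccccc1)c1cc(Br)c(O)cc1O | intermediate
4 | 6-bromo-7-hydroxy-2-(2-phenylethyl)-4H-chromen-4-one | O=c1cc(CCc2ccccc2)oc2cc(O)c(Br)cc12 | intermediate
5 | 2,3-dimethoxybenzoic acid | COc1cccc(C(=O)O)c1OC | starting material
6 | 6-bromo-4-oxo-2-(2-phenylethyl)-4H-chromen-7-yl 2,3-dimethoxybenzoate | O=c1cc(CCc2ccccc2)oc2cc(OC(=O)c3cccc(OC)c3OC)c(Br)cc12 | intermediate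
7 | lactone-bridged biaryl: O7→carboxyl lactone of 6-(2-carboxy-3,4-dimethoxyphenyl)-7-hydroxy-2-(2-phenylethyl)-4H-chromen-4-one | O=c1cc(CCc2ccccc2)oc2cc3OC(=O)c4c(OC)c(OC)ccc4-c3cc12 | intermediate
8 | 4-phenylbutan-2-one | CC(=O)CCc1ccccc1 | starting material
9 | lithium 4-phenylbut-1-en-2-olate (kinetic enolate, formed in the flask) | [Li+].[O-]C(=C)CCc1ccccc1 | intermediate
10 | 1-{6-[7-hydroxy-4-oxo-2-(2-phenylethyl)-4H-chromen-6-yl]-2,3-dimethoxyphenyl}-5-phenylpentane-1,3-dione | O=c1cc(CCc2ccccc2)oc2cc(O)c(-c3ccc(OC)c(OC)c3C(=O)CC(=O)CCc3ccccc3)cc12 | intermediate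
11 | 1-{2,3-dihydroxy-6-[7-hydroxy-4-oxo-2-(2-phenylethyl)-4H-chromen-6-yl]phenyl}-5-phenylpentane-1,3-dione (catechol diketone, formed in the flask) | O=c1cc(CCc2ccccc2)oc2cc(O)c(-c3ccc(O)c(O)c3C(=O)CC(=O)CCc3ccccc3)cc12 | intermediate
12 | 8-hydroxy-5-[7-hydroxy-4-oxo-2-(2-phenylethyl)-4H-chromen-6-yl]-2-(2-phenylethyl)-4H-chromen-4-one | O=c1cc(CCc2ccccc2)oc2cc(O)c(-c3ccc(O)c4oc(CCc5ccccc5)cc(=O)c34)cc12 | target

**Step count.** Total: 5 steps. Longest linear sequence: 5 steps (1 → 4 → 6 → 7 → 10 → 12).

**Steps most likely to fail**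

Step 3. Acyl transfer from the activated aryl ester to carbonate or pivalate, or protodebromination at C6, may outrun the C–H palladation, so that the tether is lost before the biaryl bond forms. The fallback makes the same C6–C5' bond by intermolecular cross-coupling and closes the lactone afterwards. It sets out from 5 and 4. Acid 5 is converted (SOCl2, then Et2NH) into N,N-diethyl-2,3-dimethoxybenzamide F1. Amide-directed ortho-lithiation (s-BuLi, TMEDA, THF, −78 °C), B(OMe)3 quench and aqueous acid should give [2-(diethylcarbamoyl)-3,4-dimethoxyphenyl]boronic acid F2. Suzuki–Miyaura coupling with bromide 4 (Pd(PPh3)4, aqueous Na2CO3, DME, 85 °C) should give N,N-diethyl-6-[7-hydroxy-4-oxo-2-(2-phenylethyl)-4H-chromen-6-yl]-2,3-dimethoxybenzamide F3. Heating F3 in AcOH should close the lactone with loss of diethylamine, and the fallback rejoins the route at 7.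

Step 4. Proton transfer may compete with acyl substitution at the hindered lactone carbonyl, either at the CH2 group attached to C2 of ring A or by equilibration of the enolate to its internal isomer. The result would be recovered lactone or branched diketone. The fallback uses a carbon nucleophile that cannot enolise and has no regiochemical ambiguity. It sets out from 7. The lithium acetylide of 4-phenylbut-1-yne (n-BuLi, THF, −78 °C; 1.2 equiv) should open the lactone to 6-[3,4-dimethoxy-2-(5-phenylpent-2-ynoyl)phenyl]-7-hydroxy-2-(2-phenylethyl)-4H-chromen-4-one F4. BBr3 in CH2Cl2 should then give 6-[3,4-dihydroxy-2-(5-phenylpent-2-ynoyl)phenyl]-7-hydroxy-2-(2-phenylethyl)-4H-chromen-4-one F5. Acid-promoted 6-endo addition of the ortho hydroxyl to the ynone (catalytic TfOH, CH2Cl2) closes the second pyranone, and the fallback rejoins the route at 12.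

Step 1. Incomplete C-deprotonation of the poorly soluble bis-phenoxide of 1, together with self-condensation of ester 2, may leave the acetyl group unacylated. The fallback is a Baker–Venkataraman sequence that sets out from 1. Acylation of both hydroxyls with 3-phenylpropanoyl chloride (Et3N, DMAP, CH2Cl2) should give 4-acetyl-6-bromo-1,3-phenylene bis(3-phenylpropanoate) F6. KOtBu in THF should move the ortho acyl group to carbon, giving 2-bromo-5-hydroxy-4-(3-oxo-5-phenylpentanoyl)phenyl 3-phenylpropanoate F7. Conc. HCl in aqueous AcOH at reflux closes the pyranone and hydrolyses the remaining aryl ester, and the fallback rejoins the route at 4.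

**Further compounds**

F1 | step 3 | N,N-diethyl-2,3-dimethoxybenzamide | CCN(CC)C(=O)c1cccc(OC)c1OC
F2 | step 3 | [2-(diethylcarbamoyl)-3,4-dimethoxyphenyl]boronic acid | CCN(CC)C(=O)c1c(B(O)O)ccc(OC)c1OC
F3 | step 3 | N,N-diethyl-6-[7-hydroxy-4-oxo-2-(2-phenylethyl)-4H-chromen-6-yl]-2,3-dimethoxybenzamide | CCN(CC)C(=O)c1c(-c2cc3c(=O)cc(CCc4ccccc4)oc3cc2O)ccc(OC)c1OC
F4 | step 4 | 6-[3,4-dimethoxy-2-(5-phenylpent-2-ynoyl)phenyl]-7-hydroxy-2-(2-phenylethyl)-4H-chromen-4-one | O=c1cc(CCc2ccccc2)oc2cc(O)c(-c3ccc(OC)c(OC)c3C(=O)C#CCCc3ccccc3)cc12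
F5 | step 4 | 6-[3,4-dihydroxy-2-(5-phenylpent-2-ynoyl)phenyl]-7-hydroxy-2-(2-phenylethyl)-4H-chromen-4-one | O=c1cc(CCc2ccccc2)oc2cc(O)c(-c3ccc(O)c(O)c3C(=O)C#CCCc3ccccc3)cc12
F6 | step 1 | 4-acetyl-6-bromo-1,3-phenylene bis(3-phenylpropanoate) | CC(=O)c1cc(Br)c(OC(=O)CCc2ccccc2)cc1OC(=O)CCc1ccccc1
F7 | step 1 | 2-bromo-5-hydroxy-4-(3-oxo-5-phenylpentanoyl)phenyl 3-phenylpropanoate | O=C(CC(=O)CCc1ccccc1)c1cc(Br)c(OC(=O)CCc2ccccc2)cc1O
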